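All runs stem from a simulated flask with made-up constants; the scatter is artificial.

Take the ratio of single product found to substrate consumed. One minus it is the diverted share δ, a correction to conversion, and the ratio itself is the usual selectivity. Write M for single product and S for substrate left, both as fractions of the substrate charged.

| setting | Thursday's | Wednesday's | flask |
|---|---|---|---|
| substrate | 0.050 M | 0.025 M | 0.050 M |
| partner | 0.050 M | 0.050 M | 0.0500 M |
| remark | the very flask that is asked about, followed so far | run made earlier |  |
| time |  |  | 20 h |

| run | time / h | single product / % | substrate / % |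
|---|---|---|---|
| Thursday's | 0.833 | 56.6 | 29.0 |
| Thursday's | 2.50 | 55.8 | 29.1 |
| Thursday's | 5.00 | 56.0 | 29.6 |
| Thursday's | 8.00 | 56.8 | 29.1 |
| Thursday's | 10.0 | 56.2 | 29.9 |
| Wednesday's | 0.667 | 60.4 | 6.5 |
| Wednesday's | 1.33 | 59.3 | 6.1 |
| Wednesday's | 2.50 | 58.8 | 6.9 |
| Wednesday's | 4.00 | 59.2 | 6.1 |
| Wednesday's | 8.00 | 58.9 | 6.6 |

(each reading ± 0.3 percentage points)

- equivalents of partner to substrate, everything else as given, that leave most single product at 20 h
- the amount of single product then, in percent of the substrate charged
- the amount of single product with the amounts as given

- a reading or a percentage of single product counts all its forms, free or not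

Ask first what must be known well. Time comes first: Thursday's last reading of M lies 0.4 percentage points below its first, against a scatter of 0.3 points, so the plateau can be carried to 20 h. Now average Thursday's readings: S is 29.3% and M is 56.3%, which gives a diverted share 0.204. An error in S reaches M scaled by 0.796, and an error in δ reaches it scaled by 71 points, so both count. Next the charge: Wednesday's run, at 2.00 equivalents, has S at 6.44% and a larger δ, at 0.366. Across both runs, with substrate changing too, δ climbs 0.162 per equivalent. For the flask as given, I commit to Thursday's 56.3%.

The forecast gives 56.3%, and 60.5% at 1.27 equiv, holding that “both runs are at equilibrium”.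

The simulation gives 56.4%, and 66.6% at 1.61 equiv, above the forecast's best.

    partner + single product → bis adduct (k = 0.629 M⁻¹ s⁻¹)
    partner + bis adduct → tris adduct (k = 0.238 M⁻¹ s⁻¹)
    substrate + partner → single product (k = 0.244 M⁻¹ s⁻¹)
    single product ⇌ isomer of the product (K = 3.10, k = 0.00238 s⁻¹)
    crystals ⇌ single product, rate k5*(cs5 - [single product]) while solid is left; crystals form when [single product] > cs5 (solubility = 0.630 mM, k = 0.129 s⁻¹)
    partner → decomposed reagent (k = 0.00133 s⁻¹)

In this flask at 20.0 h, with 29.2% of substrate left, δ stands at 0.203. Now take the neighbour charged with 0.085 M of partner, 1.70 equiv: the line gives δ of 0.317, and its 5.45% of substrate left then means 64.6% of single product. That neighbour holds 66.3%, a δ of 0.299.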